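Capture of L cannot outrun its supply: in alder, Q feeds L with a forward half-life of 0.19 h, and whatever Z fails to catch can go back to Q.

    Q ⇌ L (K1 = 0.028, k1 = 9.9 × 10⁻⁴ s⁻¹)
    L → E (k2 = 5.7 × 10⁻⁴ s⁻¹)
    Z + L → Z.L (k3 = 0.37 M⁻¹ s⁻¹)
    L ⇌ J (K4 = 0.032, k4 = 0.19 s⁻¹)
    Z + J → Z.J (k5 = 6.5 M⁻¹ s⁻¹)

| setting | alder | birch | cedar | ash |
|---|---|---|---|---|
| Q | 0.012 M | 0.025 M | 0.050 M | 0.10 M |
| Z | 1.50 equiv | 1.50 equiv | 1.50 equiv | 1.50 equiv |
| time | 1.0 h | 1.0 h | 1.0 h | 1.0 h |

- "hardly changes" means that all values lie within two and a half points (for a concentration: within two and a half percent of the largest)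
- run time (alder): 1.0 h

1. [Z.L] at the end for alder, birch, cedar, ash, in this order
2. how the row runs (hardly changes / rises, then falls / falls all the way / rises all the way / falls, then rises)

My own reckoning treats L as short-lived, in steady state. L returns to Q with a first-order constant r, the forward constant of Q ⇌ L over its equilibrium constant: 0.0354 s⁻¹. That is faster than the leak to E, so I drop the leak. J goes back to L faster than Z catches it, even at ash's charge, so J stays at a fixed small fraction of L. Z then catches L by two doors, directly and through J, with a summed constant κ: 0.578 M⁻¹ s⁻¹.

Now the crossing: c× is r over κ, the [Z] at which L is as likely to be caught as to return to Q, here 0.0612 M. It plays the part of a Michaelis constant, with Z as the saturating partner. The fraction of opened Q that is caught is f = [Z]/([Z] + c×), and Q decays with the forward constant times f. Of what is caught, Z.L takes 64.0%. I hold Z at its charge, which flatters every flask, since Z is consumed.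

| Flask | [Z] charged | f | Q left at the hour | [Z.L] reckoned |
|---|---|---|---|---|
| alder | 0.0180 M | 22.7% | 44.5% | 0.00427 M |
| birch | 0.0375 M | 38.0% | 25.8% | 0.0119 M |
| cedar | 0.0750 M | 55.1% | 14.0% | 0.0275 M |
| ash | 0.150 M | 71.0% | 7.95% | 0.0589 M |

Read it downward. In alder, Z stands below the crossing, so most opened Q closes again. Birch is still below it. Cedar's charge has passed it, yet with f at 55.1% return to Q still competes with capture. Ash catches 71.0% of what opens. Each row brings more Q and a larger f, so I commit to a row that rises at each step.

The forecast gives 0.0037 M, 0.0104 M, 0.0254 M and 0.0575 M, and says the row rises all the way: “Higher loading therefore gives both more material and a higher conversion in the hour”. My column stands above it in each flask .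

The simulation gives 0.00366 M, 0.0104 M, 0.0253 M and 0.0575 M; the row rises all the way, as the forecast said. By the hour, ash's Z has come down to 0.0636 M, level with c×. The forecast's ash value fails if the step J → L is taken away. L then competes for Z against a one-way loss to J as well as its return to Q, so the crossing for Z.L moves to 0.609 M, above ash's charge. Of the Q lost for good, Z.L then takes direct capture over capture plus the loss to J, 22.6% with Z held at ash's charge. The same reckoning, counting the return to Q once, gives 0.0216 M, and the simulated ash run gives 0.0157 M.

Its constants were chosen freely, and the outcome is calculated.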